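The macrocycle is cut at the diaryl ether bond between the oxygen on the para-phenylene ring B and C3 of the ketone-bearing ring D (C1 acyl, C3 ether, C4 and C5 hydroxyl). The key step closes the 18-membered ring by intramolecular SNAr of the ring B phenoxide on the C3–F bond of ring D. It exploits the fact that C3 lies ortho to the hydroxylated C4, itself para to the acyl carbon C1: C4 is carried as a formyl-bearing carbon that activates the neighbouring fluoride, and Dakin oxidation later turns CHO into the C4 hydroxyl. The precursor is an open-chain phenol whose ring D is a 3-fluoro-4-formyl-5-methoxyphenyl ketone.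

Key step: step 7

Remark: the target has no stereocentre. Ring A is the 1,2,3-trisubstituted ring with one hydroxyl and ring C is the meta-phenylene ring. Compounds 3, 5 and 9 are taken to be commercially available.

Step 1
Reactants: 1 3-hydroxyphenylacetic acid
Product: 2 2-(3-hydroxyphenyl)-N-methoxy-N-methylacetamide
Conditions: MeNHOMe·HCl, EDC·HCl, HOBt (cat.), N-methylmorpholine, CH2Cl2, 0 °C → rt
Reagents that add atoms: N,O-dimethylhydroxylamine hydrochloride, CNOC.Cl
Why: Carbodiimide-mediated amide coupling (Weinreb amide formation), in which the amine should outcompete the phenol for the active ester, so the phenol needs no protection.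

Step 2
Reactants: 2 2-(3-hydroxyphenyl)-N-methoxy-N-methylacetamide; 3 2-fluoro-3-methoxybenzaldehyde
Product: 4 2-[3-(2-formyl-6-methoxyphenoxy)phenyl]-N-methoxy-N-methylacetamide
Conditions: K2CO3, DMA, 120 °C
Reagents that add atoms: none
Why: Nucleophilic aromatic substitution (SNAr) of the fluoride, activated by the ortho formyl group, by the potassium phenoxide of 2; the aldehyde and the Weinreb amide are inert to carbonate.

Step 3
Reactants: 4 2-[3-(2-formyl-6-methoxyphenoxy)phenyl]-N-methoxy-N-methylacetamide; 5 (4-benzyloxybenzyl)triphenylphosphonium chloride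
Product: 7 2-[3-(2-{2-[4-(benzyloxy)phenyl]ethenyl}-6-methoxyphenoxy)phenyl]-N-methoxy-N-methylacetamide (E/Z mixture), via benzylic phosphorus ylide 6 (not isolated)
Conditions: K2CO3, 18-crown-6 (cat.), CH2Cl2, reflux
Reagents that add atoms: none
Why: Wittig olefination with a semistabilised benzylic ylide, which should attack only the aldehyde; the alkene geometry is irrelevant because the double bond is saturated in step 4.

Step 4
Reactants: 7 stilbene Weinreb amide (E/Z mixture)
Product: 8 2-[3-(2-[2-(4-hydroxyphenyl)ethyl]-6-methoxyphenoxy)phenyl]-N-methoxy-N-methylacetamide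
Conditions: H2 (1 atm), 10% Pd/C, EtOAc/EtOH, rt
Reagents that add atoms: none
Why: Catalytic hydrogenation saturates the stilbene and hydrogenolysis cleaves the benzyl ether in the same operation, while the methyl ether, the diaryl ether and the Weinreb amide should persist at one atmosphere.

Step 5
Reactants: 9 4-bromo-2-fluoro-6-methoxybenzaldehyde
Product: 10 5-bromo-2-(dimethoxymethyl)-1-fluoro-3-methoxybenzene
Conditions: HC(OMe)3, p-TsOH·H2O (cat.), MeOH, reflux
Reagents that add atoms: trimethyl orthoformate, COC(OC)OC; methanol, CO
Why: Acid-catalysed acetalisation, with the orthoformate as water scavenger, masks the aldehyde against the organomagnesium chemistry of step 6.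

Step 6
Reactants: 10 5-bromo-2-(dimethoxymethyl)-1-fluoro-3-methoxybenzene; 8 2-[3-(2-[2-(4-hydroxyphenyl)ethyl]-6-methoxyphenoxy)phenyl]-N-methoxy-N-methylacetamide
Product: 13 2-fluoro-4-{2-[3-(2-[2-(4-hydroxyphenyl)ethyl]-6-methoxyphenoxy)phenyl]acetyl}-6-methoxybenzaldehyde, via arylmagnesium chloride 11 (not isolated), via ketone dimethyl acetal 12 (not isolated)
Conditions: 10, i-PrMgCl·LiCl, THF, 0 °C → rt; then 8 (pre-treated with i-PrMgCl, 1 equiv, THF, −20 °C), 0 °C → rt; then 2 M HCl, THF, rt
Reagents that add atoms: water, O
Why: Bromine–magnesium exchange gives an unhindered aryl Grignard reagent whose addition to the Weinreb amide (Weinreb ketone synthesis; the phenol is first converted into its magnesium salt) stops at the chelated tetrahedral adduct, and aqueous acid then releases the ketone and hydrolyses the acetal to the aldehyde.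

Step 7
Reactants: 13 2-fluoro-4-{2-[3-(2-[2-(4-hydroxyphenyl)ethyl]-6-methoxyphenoxy)phenyl]acetyl}-6-methoxybenzaldehyde
Product: 14 macrocyclic aldehyde (target skeleton with ring A OMe and ring D C4-CHO and C5-OMe)
Conditions: Cs2CO3, DMF (0.003 M, slow addition of 13), 4 Å MS, 90 °C, Ar
Reagents that add atoms: none
Why: Intramolecular SNAr by addition–elimination: the caesium phenoxide of ring B adds to the fluorine-bearing C3 of ring D to give a Meisenheimer complex whose charge is delocalised onto the ortho formyl group at C4 and stabilised inductively by the ketone at C1, and loss of fluoride restores aromaticity. The closest known reaction type is the macrocyclising SNAr etherification of phenols with ortho-activated fluoroarenes used for cyclic diaryl ether natural products. The 18-membered ring closes in a formal 18-exo-trig mode onto the C3=C4 bond of ring D, whose far end C4 and its formyl group lie outside the new ring. No stereocentre is formed. The step needs site selectivity, secured because fluoride is the only good nucleofuge ortho to the formyl group (the C5 methoxy is far less labile), and it needs O-arylation by the phenoxide to win over reactions of the ketone enolate and ring closure to win over chain growth. The enolate cannot reach the formyl group or the C–F carbon of its own ring D, so its reactions are intermolecular only and, like oligomerisation, are suppressed by high dilution with slow addition under argon.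

Step 8
Reactants: 14 macrocyclic aldehyde
Product: 16 macrocyclic phenol (target skeleton with ring A OMe and ring D C4-OH and C5-OMe), via aryl formate 15 (not isolated)
Conditions: mCPBA, CH2Cl2, 0 °C → rt; aqueous NaHCO3 wash; then K2CO3 (cat.), MeOH, rt
Reagents that add atoms: meta-chloroperbenzoic acid, OOC(=O)c1cccc(Cl)c1
Why: Dakin-type oxidation, in which Baeyer–Villiger oxidation of the aldehyde with migration of the aryl group flanked by two ortho oxygen substituents gives the aryl formate, which is methanolysed in the same flask; the aryl benzyl ketone should react far more slowly with the unactivated peracid.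

Step 9
Reactants: 16 macrocyclic phenol
Product: 17 Marchantin G
Conditions: BBr3, CH2Cl2, −78 °C → rt; then H2O
Reagents that add atoms: none
Why: Lewis-acid cleavage of aryl methyl ethers by BBr3 removes both methyl groups while the diaryl ethers and the ketone should survive, and hydrolytic work-up releases the three phenols.

Compound list
1 | 3-hydroxyphenylacetic acid | OC(=O)Cc1cccc(O)c1 | starting material
2 | 2-(3-hydroxyphenyl)-N-methoxy-N-methylacetamide | CON(C)C(=O)Cc1cccc(O)c1 | intermediate
3 | 2-fluoro-3-methoxybenzaldehyde | O=Cc1cccc(OC)c1F | starting material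
4 | 2-[3-(2-formyl-6-methoxyphenoxy)phenyl]-N-methoxy-N-methylacetamide | O=Cc1cccc(OC)c1Oc1cccc(CC(=O)N(C)OC)c1 | intermediate
5 | (4-benzyloxybenzyl)triphenylphosphonium chloride | [Cl-].c1ccccc1[P+](Cc1ccc(OCc2ccccc2)cc1)(c1ccccc1)c1ccccc1 | starting material
6 | [4-(benzyloxy)benzylidene]triphenylphosphorane (ylide, not isolated) | c1ccccc1P(=Cc1ccc(OCc2ccccc2)cc1)(c1ccccc1)c1ccccc1 | intermediate
7 | 2-[3-(2-{2-[4-(benzyloxy)phenyl]ethenyl}-6-methoxyphenoxy)phenyl]-N-methoxy-N-methylacetamide, mixture of E and Z isomers, both used (drawn without alkene geometry) | CON(C)C(=O)Cc1cccc(c1)Oc1c(OC)cccc1C=Cc1ccc(OCc2ccccc2)cc1 | intermediate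
8 | 2-[3-(2-[2-(4-hydroxyphenyl)ethyl]-6-methoxyphenoxy)phenyl]-N-methoxy-N-methylacetamide | CON(C)C(=O)Cc1cccc(c1)Oc1c(OC)cccc1CCc1ccc(O)cc1 | intermediate
9 | 4-bromo-2-fluoro-6-methoxybenzaldehyde | O=Cc1c(F)cc(Br)cc1OC | starting material
10 | 5-bromo-2-(dimethoxymethyl)-1-fluoro-3-methoxybenzene | COC(OC)c1c(F)cc(Br)cc1OC | intermediate
11 | [4-(dimethoxymethyl)-3-fluoro-5-methoxyphenyl]magnesium chloride, LiCl complex (not isolated) | COC(OC)c1c(F)cc(cc1OC)[Mg]Cl | intermediate
12 | 1-[4-(dimethoxymethyl)-3-fluoro-5-methoxyphenyl]-2-[3-(2-[2-(4-hydroxyphenyl)ethyl]-6-methoxyphenoxy)phenyl]ethanone (not isolated) | COC(OC)c1c(F)cc(cc1OC)C(=O)Cc1cccc(c1)Oc1c(OC)cccc1CCc1ccc(O)cc1 | intermediate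
13 | 2-fluoro-4-{2-[3-(2-[2-(4-hydroxyphenyl)ethyl]-6-methoxyphenoxy)phenyl]acetyl}-6-methoxybenzaldehyde | O=Cc1c(F)cc(cc1OC)C(=O)Cc1cccc(c1)Oc1c(OC)cccc1CCc1ccc(O)cc1 | intermediate
14 | macrocyclic aldehyde: the 18-membered ring of the target with OMe on ring A and, on ring D, CHO at C4 and OMe at C5 | O=C1Cc2cccc(c2)Oc2c(OC)cccc2CCc2ccc(cc2)Oc2cc1cc(OC)c2C=O | intermediate
15 | formate ester of 16 at the ring D C4 oxygen (not isolated) | O=C1Cc2cccc(c2)Oc2c(OC)cccc2CCc2ccc(cc2)Oc2cc1cc(OC)c2OC=O | intermediate
16 | macrocyclic phenol: the target with OMe on ring A and on ring D C5, free OH on ring D C4 | O=C1Cc2cccc(c2)Oc2c(OC)cccc2CCc2ccc(cc2)Oc2cc1cc(OC)c2O | intermediate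
17 | Marchantin G | O=C1Cc2cccc(c2)Oc2c(O)cccc2CCc2ccc(cc2)Oc2cc1cc(O)c2O | target

Total step count: 9.
Longest linear sequence: 8 steps (steps 1, 2, 3, 4, 6, 7, 8, 9); step 5 is a one-step side branch.

Steps most likely to fail

Step 7 (key step). The carbonate base may enolise the deoxybenzoin ketone, and the enolate may then be consumed by intermolecular aldol condensation with the formyl group instead of the ring closing. The fallback masks the ketone as a carbinol during ring closure. It sets out from 12, isolated by quenching step 6 with aqueous NH4Cl instead of HCl. NaBH4 in MeOH at 0 °C should reduce the ketone to the racemic carbinol acetal F1. Aqueous HCl in THF should then free the aldehyde to give the racemic hydroxy aldehyde F2. The same SNAr closure (Cs2CO3, DMF, high dilution, 90 °C), now without an enolisable ketone, should give the racemic macrocyclic carbinol aldehyde F3. Dess–Martin periodinane in CH2Cl2 with NaHCO3 should oxidise the benzylic alcohol to the ketone, and the fallback comes back to the route at 14.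

Step 8. Hydride may migrate in place of the aryl group because of the para acyl substituent, which would give a carboxylic acid, and the peracid may also insert oxygen at the bridge ketone. The fallback replaces the peracid oxidation by a classical Dakin oxidation of an ortho-hydroxybenzaldehyde. It sets out from 14. BCl3 in CH2Cl2 (−78 → 0 °C) should cleave only the methyl ether ortho to the formyl group, through a boron chelate, to give the salicylaldehyde F4. Alkaline hydrogen peroxide (H2O2, NaOH, THF/H2O, 0 °C, under N2) is driven by the ortho phenoxide and does not touch the ketone, and should give the catechol monomethyl ether F5. BBr3 under the conditions of step 9 then removes the remaining ring A methyl ether, and the fallback comes back to the route at 17.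

Step 2. The fluoride of 3 is flanked by the formyl and the methoxy group, so substitution may be slow enough for thermal degradation of the aldehyde to compete at the temperature required. The fallback replaces addition–elimination by a copper-catalysed Ullmann ether coupling of 2 with commercially available 2-bromo-3-methoxybenzaldehyde (CuI, N,N-dimethylglycine hydrochloride, Cs2CO3, dioxane, 90 °C), in which the ortho formyl group assists the coupling. It sets out from 2 and comes back to the route at 4; compounds made on its way: none F0.

Further compounds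
F1 | step 7 | racemic 1-[4-(dimethoxymethyl)-3-fluoro-5-methoxyphenyl]-2-[3-(2-[2-(4-hydroxyphenyl)ethyl]-6-methoxyphenoxy)phenyl]ethanol | COC(OC)c1c(F)cc(cc1OC)C(O)Cc1cccc(c1)Oc1c(OC)cccc1CCc1ccc(O)cc1
F2 | step 7 | racemic 2-fluoro-4-{1-hydroxy-2-[3-(2-[2-(4-hydroxyphenyl)ethyl]-6-methoxyphenoxy)phenyl]ethyl}-6-methoxybenzaldehyde | O=Cc1c(F)cc(cc1OC)C(O)Cc1cccc(c1)Oc1c(OC)cccc1CCc1ccc(O)cc1
F3 | step 7 | racemic macrocyclic carbinol aldehyde (14 with the bridge ketone reduced to CH–OH) | OC1Cc2cccc(c2)Oc2c(OC)cccc2CCc2ccc(cc2)Oc2cc1cc(OC)c2C=O
F4 | step 8 | macrocyclic salicylaldehyde (14 with free OH at ring D C5) | O=C1Cc2cccc(c2)Oc2c(OC)cccc2CCc2ccc(cc2)Oc2cc1cc(O)c2C=O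
F5 | step 8 | Marchantin G ring A mono-methyl ether | O=C1Cc2cccc(c2)Oc2c(OC)cccc2CCc2ccc(cc2)Oc2cc1cc(O)c2O
F0 | step 2 | none | none
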